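Readings and results were generated by integration from invented constants, noise included.

If amber is elm with its starting material merely handed in over 15.0 min, then the question is how much a portion added late can still do.

all flasks: coupling partner 0.128 M

| flask | starting material | second substrate | precatalyst | remark | time |
|---|---|---|---|---|---|
| elm | 0.085 M | 0.0425 M | 16 mM | run made earlier |  |
| larch | 0.085 M | 0.0425 M | 8 mM | run made earlier |  |
| alder | 0.085 M | 0.0425 M | 32 mM | run made earlier |  |
| amber | 0.085 M (fed, over 15.0 min) | 0.0425 M | 16 mM | all but starting material at the start; starting material goes in evenly over 15.0 min, the run ends at 15 min | 15 min |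
| red | 0.085 M | 0.0425 M | 16 mM | a single well-mixed tank run continuously and read at steady state, 15 min in it on average |  |
| grey | 0.085 M | 0.0425 M | 16 mM | a closed flask charged with all of it at once and left for 15 min | 15 min |
| violet | 0.085 M | 0.0425 M (fed, over 15.0 min) | 16 mM | all but second substrate at the start; second substrate goes in evenly over 15.0 min, the run ends at 15 min | 15 min |

| run | time / min | target / % | starting material / % |
|---|---|---|---|
| elm | 2.00 | 1.5 | 98.8 |
| elm | 4.00 | 5.5 | 94.8 |
| elm | 6.00 | 10.8 | 89.3 |
| elm | 8.00 | 16.5 | 83.2 |
| elm | 10.0 | 22.7 | 78.1 |
| elm | 12.0 | 27.9 | 72.3 |
| elm | 15.0 | 36.3 | 64.2 |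
| larch | 1.33 | 0.1 | 99.8 |
| larch | 2.50 | 1.0 | 99.1 |
| larch | 4.00 | 3.3 | 97.5 |
| larch | 5.00 | 3.7 | 95.7 |
| larch | 6.00 | 6.2 | 94.6 |
| larch | 8.00 | 9.5 | 90.6 |
| larch | 10.0 | 13.5 | 87.1 |
| alder | 1.33 | 1.4 | 98.9 |
| alder | 2.50 | 4.2 | 95.9 |
| alder | 4.00 | 10.5 | 89.6 |
| alder | 5.00 | 13.7 | 85.6 |
| alder | 6.00 | 18.5 | 81.5 |
| alder | 8.00 | 27.7 | 72.4 |
| alder | 10.0 | 34.8 | 64.7 |

(scatter of a reading: 0.3 percentage points)

- the stated concentrations are those of everything mixed, before any reaction; amounts are the same in each set-up
- the feed brings no volume worth counting
- the earlier runs were made in a closed, stirred flask

- the set-up with the highest amount of target at the outlet or at the end, in percent of the starting material put in ("none" if the first two lie within 2 percentage points) (amber / red / grey / violet / none)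
- amount of target at the outlet or at the end, in percent of the starting material put in, amber
- amount of target at the outlet or at the end, in percent of the starting material put in, red
- amount of target at the outlet or at the end, in percent of the starting material put in, grey
- amount of target at the outlet or at the end, in percent of the starting material put in, violet

Elm's target grows 3.67-fold from 2.00 min to 4.00 min, which reads as a catalyst still forming, so the steady late line in elm need not mean that the amount of starting material doesn't count. I assume that it does count: each molecule has the same chance per minute, however many stand beside it (pseudo-first-order in starting material).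

At 7.50 min, amber has received half of its charge while elm still holds 84.7%, so amber then has less to work on. Elm's stock goes on falling, to 64.2% at 15.0 min, while amber's is still being filled.

So I follow one average portion, the one entering amber at mid-feed, and I take catalyst and coupling partner to be as in elm. Elm gives 75.8% as the part of the starting material standing at mid-feed that still stands at the end, which I call the staying share. My reckoning for amber is therefore about 24.2% of target, below elm's 36.3%. For red and violet I have no reckoning of my own.

The forecast differs on amber. It gives amber 35%, red 37%, grey 36.3% and violet 34%, with best none, and says of the two fed flasks: “feeds outpace consumption, so rates barely suffer”.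

The flasks give amber 24.3%, red 33.2%, grey 35.8% and violet 38.7%, so the best is violet.

    precatalyst → catalyst (k = 0.0710 min⁻¹)
    second substrate + coupling partner + catalyst → catalyst + second product (k = 190 L² mol⁻² min⁻¹)
    starting material + coupling partner + catalyst → catalyst + target (k = 55.0 L² mol⁻² min⁻¹)

Amber's 24.3% stands beside the 24.2% from the staying share. In grey at 6.92 min, the second substrate uses coupling partner 1.2 times as fast as the target step does, and at 7.50 min violet still has 84.2% of its coupling partner against grey's 75.6%.

A neighbour of grey is charged with 0.051 M of coupling partner, 0.398 of the usual charge; the target step above is first order in coupling partner, so as a rough estimate I count the neighbour's 15.0 min as that fraction of elm's 15.0 min. Raising the whole-run share, the staying share times the mid-feed reading, to that power gives about 16.2% of target; the computed flask gives 15.0%.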